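Retrosynthesis (carotenoid numbering; primed atoms lie on the side of the epsilon ring, ring E; unprimed atoms on the side of the hydroxylated beta ring, ring B): the O3 silyl ether is removed last, then the C14'–C15' single bond and the C13'–CH3 bond are cut together. This gives the C18 terminal alkyne 24 (C13'≡C14'–H) and the C21 (E)-alkenyl iodide 13 (iodine on C15').
Enabling feature: C14' carries only H and C13' a methyl group inside an E-trisubstituted alkene, the retron of syn methyl-metalation of a terminal alkyne. One flask therefore makes the methyl branch, the C13'=C14' geometry and the fragment-joining bond, and completes the C40 nonaene-yne chain.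
Iodide 13 is grown outward from ring B: enol triflate (C5=C6), Sonogashira coupling (C6–C7, keeps C7≡C8), allylic oxidation, Horner–Wadsworth–Emmons olefination (C11=C12), nitrile reduction, Takai iodo-olefination (C15=C15').
Alkyne 24 is grown outward from ring E: ketone-to-alkyne conversion (C9'≡C10'), methylalumination and coupling with a C4 chloroenyne (C10'–C11'), desilylation; the same reaction type then serves as the key step.
Stereochemistry: C6' comes from (R)-alpha-ionone and C3 from C4 of (4R,6R)-actinol; all alkene geometries come from syn carbometalation, stereoretentive cross-coupling, E-selective olefinations and one E-configured building block (C9=C10).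

Key step: step 12

Assumption: (R)-alpha-ionone and (4R,6R)-actinol are taken as purchasable in high enantiomeric purity; the phosphonate 8 is used as its E isomer.

Step 1
Reactants: 1 (4R,6R)-4-hydroxy-2,2,6-trimethylcyclohexan-1-one ((4R,6R)-actinol)
Product: 2 (4R,6R)-4-[(tert-butyldimethylsilyl)oxy]-2,2,6-trimethylcyclohexan-1-one
Conditions: TBSCl, imidazole, DMF, 0 °C to rt
Reagents that add atoms: tert-butyldimethylsilyl chloride, CC(C)(C)[Si](C)(C)Cl
Why: Imidazole-mediated silyl ether formation on the unhindered secondary alcohol masks the only protic site before the enolate and organometallic steps and touches no stereocentre.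

Step 2
Reactants: 2 (4R,6R)-4-[(tert-butyldimethylsilyl)oxy]-2,2,6-trimethylcyclohexan-1-one
Product: 4 (4R)-4-[(tert-butyldimethylsilyl)oxy]-2,6,6-trimethylcyclohex-1-en-1-yl trifluoromethanesulfonate, via lithium enolate 3 (not isolated)
Conditions: LiN(iPr)2, THF, −78 °C; then PhNTf2, −78 °C to rt
Reagents that add atoms: N-phenylbis(trifluoromethanesulfonimide), O=S(=O)(N(c1ccccc1)S(=O)(=O)C(F)(F)F)C(F)(F)F
Why: In this enol triflate formation the ketone can enolise only towards the methyl-bearing alpha carbon (the other alpha carbon is quaternary), so O-triflation should give the tetrasubstituted C5=C6 alkene of ring B with the leaving group on C6; the methyl-bearing stereocentre of 2 is erased and the silyloxy-bearing one (future C3) is untouched.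

Step 3
Reactants: 4 (4R)-4-[(tert-butyldimethylsilyl)oxy]-2,6,6-trimethylcyclohex-1-en-1-yl trifluoromethanesulfonate; 5 (2E)-3-methylpent-2-en-4-yn-1-ol
Product: 6 (2E)-5-[(4R)-4-[(tert-butyldimethylsilyl)oxy]-2,6,6-trimethylcyclohex-1-en-1-yl]-3-methylpent-2-en-4-yn-1-ol
Conditions: Pd(PPh3)4 (5 mol %), CuI (10 mol %), Et3N, DMF, rt to 50 °C
Reagents that add atoms: none
Why: Sonogashira coupling of the alkenyl triflate with the terminal alkyne should form the C6–C7 bond and install C7≡C8 directly, the E geometry of C9=C10 arriving intact with building block 5.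

Step 4
Reactants: 6 (2E)-5-[(4R)-4-[(tert-butyldimethylsilyl)oxy]-2,6,6-trimethylcyclohex-1-en-1-yl]-3-methylpent-2-en-4-yn-1-ol
Product: 7 (2E)-5-[(4R)-4-[(tert-butyldimethylsilyl)oxy]-2,6,6-trimethylcyclohex-1-en-1-yl]-3-methylpent-2-en-4-ynal
Conditions: MnO2, CH2Cl2, rt, dark
Reagents that add atoms: none
Why: Allylic alcohol oxidation with MnO2 is selective for the primary allylic hydroxyl and should leave the enyne, the silyl ether and the alkene geometry unchanged.

Step 5
Reactants: 7 (2E)-5-[(4R)-4-[(tert-butyldimethylsilyl)oxy]-2,6,6-trimethylcyclohex-1-en-1-yl]-3-methylpent-2-en-4-ynal; 8 diethyl [(2E)-3-cyano-2-methylprop-2-en-1-yl]phosphonate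
Product: 10 (2E,4E,6E)-9-[(4R)-4-[(tert-butyldimethylsilyl)oxy]-2,6,6-trimethylcyclohex-1-en-1-yl]-3,7-dimethylnona-2,4,6-trien-8-ynenitrile, via sodium phosphonate carbanion 9 (not isolated)
Conditions: 8, NaH, THF, 0 °C; then 7, 0 °C to rt; chromatography to remove the minor C13=C14 Z isomer
Reagents that add atoms: none
Why: Horner–Wadsworth–Emmons olefination with the stabilised allylic phosphonate anion should form C11=C12 with E geometry and deliver the C13 methyl-branched unit in one operation.

Step 6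
Reactants: 10 (2E,4E,6E)-9-[(4R)-4-[(tert-butyldimethylsilyl)oxy]-2,6,6-trimethylcyclohex-1-en-1-yl]-3,7-dimethylnona-2,4,6-trien-8-ynenitrile
Product: 12 (2E,4E,6E)-9-[(4R)-4-[(tert-butyldimethylsilyl)oxy]-2,6,6-trimethylcyclohex-1-en-1-yl]-3,7-dimethylnona-2,4,6-trien-8-ynal, via N-aluminio aldimine 11 (not isolated)
Conditions: iBu2AlH (1.3 equiv), toluene, −78 °C; then wet SiO2, 0 °C
Reagents that add atoms: water, O
Why: Partial reduction of a nitrile stops after one hydride transfer at the aluminium aldimine, which is hydrolysed on work-up to the conjugated aldehyde without disturbing the polyene, alkyne or silyl ether.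

Step 7
Reactants: 12 (2E,4E,6E)-9-[(4R)-4-[(tert-butyldimethylsilyl)oxy]-2,6,6-trimethylcyclohex-1-en-1-yl]-3,7-dimethylnona-2,4,6-trien-8-ynal
Product: 13 tert-butyl{[(1R)-4-[(3E,5E,7E,9E)-10-iodo-3,7-dimethyldeca-3,5,7,9-tetraen-1-yn-1-yl]-3,5,5-trimethylcyclohex-3-en-1-yl]oxy}dimethylsilane
Conditions: CrCl2 (8 equiv), CHI3 (2.5 equiv), THF–dioxane, 0 °C to rt, dark
Reagents that add atoms: iodoform, IC(I)I
Why: Takai iodo-olefination adds a geminal dichromium carbenoid to the aldehyde and eliminates anti-periplanar, which should give the E alkenyl iodide at C15=C15' under neutral conditions tolerated by the enyne and silyl ether.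

Step 8
Reactants: 14 (3E)-4-[(1R)-2,6,6-trimethylcyclohex-2-en-1-yl]but-3-en-2-one ((R)-alpha-ionone)
Product: 18 (6R)-6-[(1E)-but-1-en-3-yn-1-yl]-1,5,5-trimethylcyclohex-1-ene, via lithium enolate 15 (not isolated), via enol phosphate 16 (not isolated), via lithium acetylide 17 (not isolated)
Conditions: LiN(iPr)2 (1.05 equiv), THF, −78 °C; ClP(O)(OEt)2, −78 °C to rt; then LiN(iPr)2 (2.3 equiv), −78 °C to rt; H2O
Reagents that add atoms: none
Why: Kinetic deprotonation of the methyl group, O-phosphorylation and base-induced elimination of the enol phosphate (methyl ketone to terminal alkyne conversion) should give the enyne, the hindered C6' hydrogen being left alone at low temperature so that the stereocentre is kept.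

Step 9
Reactants: 19 (E)-1,2-dichloroethene; 20 ethynyltrimethylsilane
Product: 21 [(3E)-4-chlorobut-3-en-1-yn-1-yl]trimethylsilane
Conditions: Pd(PPh3)4 (3 mol %), CuI (6 mol %), n-BuNH2, Et2O, rt, fivefold excess of 19
Reagents that add atoms: none
Why: Sonogashira mono-coupling of the dichloroalkene proceeds with retention of the E geometry, and the excess of 19 should suppress the second coupling.

Step 10
Reactants: 18 (6R)-6-[(1E)-but-1-en-3-yn-1-yl]-1,5,5-trimethylcyclohex-1-ene; 21 [(3E)-4-chlorobut-3-en-1-yn-1-yl]trimethylsilane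
Product: 23 trimethyl{(3E,5E,7E)-6-methyl-8-[(1R)-2,6,6-trimethylcyclohex-2-en-1-yl]octa-3,5,7-trien-1-yn-1-yl}silane, via alkenylalane 22 (not isolated)
Conditions: Me3Al (2 equiv), Cp2ZrCl2 (0.25 equiv), (CH2Cl)2, rt; volatiles removed in vacuo; then 21, ZnCl2 (1 equiv), Pd(PPh3)4 (5 mol %), THF, rt to 45 °C
Reagents that add atoms: trimethylaluminium, C[Al](C)C
Why: Zirconium-catalysed syn methylalumination puts the methyl group on C9' and aluminium on C10' (E C9'=C10'), and the Pd/Zn-co-catalysed Negishi coupling with the alkyne-activated alkenyl chloride should then form C10'–C11' with retention at both alkenes.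

Step 11
Reactants: 23 trimethyl{(3E,5E,7E)-6-methyl-8-[(1R)-2,6,6-trimethylcyclohex-2-en-1-yl]octa-3,5,7-trien-1-yn-1-yl}silane
Product: 24 (6R)-1,5,5-trimethyl-6-[(1E,3E,5E)-3-methylocta-1,3,5-trien-7-yn-1-yl]cyclohex-1-ene
Conditions: K2CO3 (cat.), MeOH–THF, rt, dark
Reagents that add atoms: none
Why: Methoxide-induced protodesilylation of the alkynylsilane frees the terminal C13'≡C14'–H alkyne under conditions too mild to affect the triene or C6'.

Step 12
Reactants: 24 (6R)-1,5,5-trimethyl-6-[(1E,3E,5E)-3-methylocta-1,3,5-trien-7-yn-1-yl]cyclohex-1-ene; 13 tert-butyl{[(1R)-4-[(3E,5E,7E,9E)-10-iodo-3,7-dimethyldeca-3,5,7,9-tetraen-1-yn-1-yl]-3,5,5-trimethylcyclohex-3-en-1-yl]oxy}dimethylsilane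
Product: 26 (3R,6'R)-3-[(tert-butyldimethylsilyl)oxy]-7,8-didehydro-beta,epsilon-carotene (O-silyl crocoxanthin), via alkenylalane 25 (not isolated)
Conditions: 24 (1.3 equiv), Me3Al (2.5 equiv), Cp2ZrCl2 (0.3 equiv), (CH2Cl)2, rt; volatiles removed in vacuo; then 13 (1.0 equiv), ZnCl2 (1 equiv), Pd2(dba)3 (2.5 mol %), P(2-furyl)3 (10 mol %), THF–DMF, rt, dark
Reagents that add atoms: trimethylaluminium, C[Al](C)C
Why: Me3Al and Cp2ZrCl2 form a bimetallic methylzirconium species that adds methyl and metal syn across the terminal C13'≡C14' triple bond of 24 with methyl on the internal carbon, giving after zirconium-to-aluminium exchange the (E)-2-methylalkenylalane 25; ZnCl2 then relays the alkenyl group to the alkenylpalladium iodide formed by oxidative addition of zerovalent palladium into the C15'–I bond of 13, and reductive elimination forges C14'–C15'. The closest known reaction type is the Negishi sequence of zirconium-catalysed carboalumination and Pd/Zn-co-catalysed alkenyl–alkenyl cross-coupling, which is established on conjugated retinoid and carotenoid polyenynes. No ring is closed and no stereocentre is created; the stereochemical content is the E geometry of C13'=C14', fixed by syn addition followed by coupling with retention, and the E geometry of C15'=C15, carried over from 13 with retention. The step needs methyl delivery to C13' only, reaction at the terminal alkyne only, and alkenyl instead of methyl transfer to palladium: the steric bias of a monosubstituted alkyne secures the first, the inertness of the trisubstituted ring E alkene and of the triene towards methylalumination secures the second, and evaporation of free Me3Al before 13 is added secures the third while also sparing the internal C7≡C8 alkyne of 13. The silyl ether on O3 removes the only protic site that would quench 25.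

Step 13
Reactants: 26 (3R,6'R)-3-[(tert-butyldimethylsilyl)oxy]-7,8-didehydro-beta,epsilon-carotene
Product: 27 (3R,6'R)-7,8-didehydro-beta,epsilon-caroten-3-ol (crocoxanthin, CNP0322200.1)
Conditions: Bu4NF, AcOH, THF, 0 °C to rt, dark, argon
Reagents that add atoms: none
Why: Fluoride-driven silyl ether cleavage under acetic acid buffering should release the C3 hydroxyl without touching the nonaene, the C7≡C8 alkyne or either stereocentre.

Compound list
1 | (4R,6R)-4-hydroxy-2,2,6-trimethylcyclohexan-1-one ((4R,6R)-actinol) | O=C1[C@H](C)C[C@@H](O)CC1(C)C | starting material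
2 | (4R,6R)-4-[(tert-butyldimethylsilyl)oxy]-2,2,6-trimethylcyclohexan-1-one | O=C1[C@H](C)C[C@@H](O[Si](C)(C)C(C)(C)C)CC1(C)C | intermediate
3 | lithium (4R)-4-[(tert-butyldimethylsilyl)oxy]-2,6,6-trimethylcyclohex-1-en-1-olate (lithium enolate, formed in the flask) | [Li+].[O-]C1=C(C)C[C@@H](O[Si](C)(C)C(C)(C)C)CC1(C)C | intermediate
4 | (4R)-4-[(tert-butyldimethylsilyl)oxy]-2,6,6-trimethylcyclohex-1-en-1-yl trifluoromethanesulfonate | O=S(=O)(OC1=C(C)C[C@@H](O[Si](C)(C)C(C)(C)C)CC1(C)C)C(F)(F)F | intermediate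
5 | (2E)-3-methylpent-2-en-4-yn-1-ol | C#C/C(C)=C/CO | starting material
6 | (2E)-5-[(4R)-4-[(tert-butyldimethylsilyl)oxy]-2,6,6-trimethylcyclohex-1-en-1-yl]-3-methylpent-2-en-4-yn-1-ol | OC/C=C(\C)C#CC1=C(C)C[C@@H](O[Si](C)(C)C(C)(C)C)CC1(C)C | intermediate
7 | (2E)-5-[(4R)-4-[(tert-butyldimethylsilyl)oxy]-2,6,6-trimethylcyclohex-1-en-1-yl]-3-methylpent-2-en-4-ynal | O=C/C=C(\C)C#CC1=C(C)C[C@@H](O[Si](C)(C)C(C)(C)C)CC1(C)C | intermediate
8 | diethyl [(2E)-3-cyano-2-methylprop-2-en-1-yl]phosphonate | CCOP(=O)(OCC)C/C(C)=C/C#N | starting material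
9 | sodium salt of the carbanion of 8 (formed in the flask) | [Na+].CCOP(=O)(OCC)[CH-]/C(C)=C/C#N | intermediate
10 | (2E,4E,6E)-9-[(4R)-4-[(tert-butyldimethylsilyl)oxy]-2,6,6-trimethylcyclohex-1-en-1-yl]-3,7-dimethylnona-2,4,6-trien-8-ynenitrile | N#C/C=C(C)/C=C/C=C(\C)C#CC1=C(C)C[C@@H](O[Si](C)(C)C(C)(C)C)CC1(C)C | intermediate
11 | N-(diisobutylaluminio) aldimine of 12 (formed in the flask) | CC(C)C[Al](CC(C)C)N=C/C=C(C)/C=C/C=C(\C)C#CC1=C(C)C[C@@H](O[Si](C)(C)C(C)(C)C)CC1(C)C | intermediate
12 | (2E,4E,6E)-9-[(4R)-4-[(tert-butyldimethylsilyl)oxy]-2,6,6-trimethylcyclohex-1-en-1-yl]-3,7-dimethylnona-2,4,6-trien-8-ynal | O=C/C=C(C)/C=C/C=C(\C)C#CC1=C(C)C[C@@H](O[Si](C)(C)C(C)(C)C)CC1(C)C | intermediate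
13 | tert-butyl{[(1R)-4-[(3E,5E,7E,9E)-10-iodo-3,7-dimethyldeca-3,5,7,9-tetraen-1-yn-1-yl]-3,5,5-trimethylcyclohex-3-en-1-yl]oxy}dimethylsilane | I/C=C/C=C(C)/C=C/C=C(\C)C#CC1=C(C)C[C@@H](O[Si](C)(C)C(C)(C)C)CC1(C)C | intermediate
14 | (3E)-4-[(1R)-2,6,6-trimethylcyclohex-2-en-1-yl]but-3-en-2-one ((R)-alpha-ionone) | CC1=CCCC(C)(C)[C@H]1/C=C/C(C)=O | starting material
15 | lithium (3E)-4-[(1R)-2,6,6-trimethylcyclohex-2-en-1-yl]buta-1,3-dien-2-olate (lithium enolate, formed in the flask) | CC1=CCCC(C)(C)[C@H]1/C=C/C(=C)[O-].[Li+] | intermediate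
16 | diethyl (3E)-4-[(1R)-2,6,6-trimethylcyclohex-2-en-1-yl]buta-1,3-dien-2-yl phosphate (enol phosphate, formed in the flask) | CC1=CCCC(C)(C)[C@H]1/C=C/C(=C)OP(=O)(OCC)OCC | intermediate
17 | lithium acetylide of 18 (formed in the flask) | CC1=CCCC(C)(C)[C@H]1/C=C/C#[C-].[Li+] | intermediate
18 | (6R)-6-[(1E)-but-1-en-3-yn-1-yl]-1,5,5-trimethylcyclohex-1-ene | CC1=CCCC(C)(C)[C@H]1/C=C/C#C | intermediate
19 | (E)-1,2-dichloroethene | Cl/C=C/Cl | starting material
20 | ethynyltrimethylsilane | C#C[Si](C)(C)C | starting material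
21 | [(3E)-4-chlorobut-3-en-1-yn-1-yl]trimethylsilane | Cl/C=C/C#C[Si](C)(C)C | intermediate
22 | dimethyl{(1E,3E)-2-methyl-4-[(1R)-2,6,6-trimethylcyclohex-2-en-1-yl]buta-1,3-dien-1-yl}alane (formed in the flask) | CC1=CCCC(C)(C)[C@H]1/C=C/C(C)=C/[Al](C)C | intermediate
23 | trimethyl{(3E,5E,7E)-6-methyl-8-[(1R)-2,6,6-trimethylcyclohex-2-en-1-yl]octa-3,5,7-trien-1-yn-1-yl}silane | CC1=CCCC(C)(C)[C@H]1/C=C/C(C)=C/C=C/C#C[Si](C)(C)C | intermediate
24 | (6R)-1,5,5-trimethyl-6-[(1E,3E,5E)-3-methylocta-1,3,5-trien-7-yn-1-yl]cyclohex-1-ene | CC1=CCCC(C)(C)[C@H]1/C=C/C(C)=C/C=C/C#C | intermediate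
25 | dimethyl{(1E,3E,5E,7E)-2,6-dimethyl-8-[(1R)-2,6,6-trimethylcyclohex-2-en-1-yl]octa-1,3,5,7-tetraen-1-yl}alane (formed in the flask) | CC1=CCCC(C)(C)[C@H]1/C=C/C(C)=C/C=C/C(C)=C/[Al](C)C | intermediate
26 | (3R,6'R)-3-[(tert-butyldimethylsilyl)oxy]-7,8-didehydro-beta,epsilon-carotene | CC1=CCCC(C)(C)[C@H]1/C=C/C(C)=C/C=C/C(C)=C/C=C/C=C(C)/C=C/C=C(\C)C#CC1=C(C)C[C@@H](O[Si](C)(C)C(C)(C)C)CC1(C)C | intermediate
27 | (3R,6'R)-7,8-didehydro-beta,epsilon-caroten-3-ol (crocoxanthin, CNP0322200.1) | CC1=CCCC(C)(C)[C@H]1/C=C/C(C)=C/C=C/C(C)=C/C=C/C=C(C)/C=C/C=C(\C)C#CC1=C(C)C[C@@H](O)CC1(C)C | target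

Total step count: 13. Longest linear sequence: 9 steps (steps 1 to 7, then 12 and 13).

Steps most likely to fail

Step 12. The methylalumination of the conjugated trienyne may be incomplete or may be diverted into abstraction of the acetylenic hydrogen. The alane may be protonated before it couples, and slow transmetalation may allow homocoupling or E/Z erosion of the light-sensitive iodotetraene. The fallback joins the same two carbons by a Stille coupling with reversed polarity and without a carbometalation in the union. It sets out from 24 and 12 and comes back at 26. Alkyne 24 is methylaluminated as in the route and alane 25 is quenched with I2 in THF at −30 °C to give (6R)-6-[(1E,3E,5E,7E)-8-iodo-3,7-dimethylocta-1,3,5,7-tetraen-1-yl]-1,5,5-trimethylcyclohex-1-ene F1. Aldehyde 12 is treated with Bu3SnCHBr2, CrCl2 and LiI in THF–DMF (chromium-mediated stannyl-olefination) to give tert-butyldimethyl{[(1R)-3,5,5-trimethyl-4-[(3E,5E,7E,9E)-3,7-dimethyl-10-(tributylstannyl)deca-3,5,7,9-tetraen-1-yn-1-yl]cyclohex-3-en-1-yl]oxy}silane F2. F1 and F2 are then coupled with Pd2(dba)3 and AsPh3 in NMP at rt in the dark to give 26.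

Step 8. Excess amide base may remove the doubly allylic C6' hydrogen, with loss of configuration or migration of the ring alkene into conjugation, and the elimination may stop at an allene. The fallback builds the chain by olefination chemistry that uses only weakly basic stabilised anions. It sets out from 14, comes back at 23, and thereby also bypasses steps 9 and 10. Ketone 14 is condensed with triethyl phosphonoacetate and NaH in THF to give ethyl (2E,4E)-3-methyl-5-[(1R)-2,6,6-trimethylcyclohex-2-en-1-yl]penta-2,4-dienoate F3 (the C9' Z isomer removed by chromatography). Reduction with iBu2AlH at −78 °C gives (2E,4E)-3-methyl-5-[(1R)-2,6,6-trimethylcyclohex-2-en-1-yl]penta-2,4-dien-1-ol F4. MnO2 in CH2Cl2 gives (2E,4E)-3-methyl-5-[(1R)-2,6,6-trimethylcyclohex-2-en-1-yl]penta-2,4-dienal F5. A Horner–Wadsworth–Emmons reaction of F5 with diethyl [3-(trimethylsilyl)prop-2-yn-1-yl]phosphonate and NaN(SiMe3)2 in THF at −78 °C to rt gives 23.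

Step 7. The chromium-mediated iodo-olefination of a conjugated aldehyde may give poor E selectivity, and the iodotetraene may isomerise or decompose in light during isolation. The fallback fixes the geometry by a syn hydrometalation. It sets out from 12 and comes back at 13. Aldehyde 12 is homologated with dimethyl (1-diazo-2-oxopropyl)phosphonate and K2CO3 in MeOH (Ohira–Bestmann alkynylation) to give tert-butyl{[(1R)-4-[(3E,5E,7E)-3,7-dimethyldeca-3,5,7-trien-1,9-diyn-1-yl]-3,5,5-trimethylcyclohex-3-en-1-yl]oxy}dimethylsilane F6. Hydrozirconation of the terminal alkyne with Cp2Zr(H)Cl in THF at rt gives the (E)-alkenylzirconocene chloride of F6 F7, which is iodinated in the same flask with I2 at 0 °C to give 13.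

Further compounds
F1 | step 12 | (6R)-6-[(1E,3E,5E,7E)-8-iodo-3,7-dimethylocta-1,3,5,7-tetraen-1-yl]-1,5,5-trimethylcyclohex-1-ene | CC1=CCCC(C)(C)[C@H]1/C=C/C(C)=C/C=C/C(C)=C/I
F2 | step 12 | tert-butyldimethyl{[(1R)-3,5,5-trimethyl-4-[(3E,5E,7E,9E)-3,7-dimethyl-10-(tributylstannyl)deca-3,5,7,9-tetraen-1-yn-1-yl]cyclohex-3-en-1-yl]oxy}silane | CCCC[Sn](CCCC)(CCCC)/C=C/C=C(C)/C=C/C=C(\C)C#CC1=C(C)C[C@@H](O[Si](C)(C)C(C)(C)C)CC1(C)C
F3 | step 8 | ethyl (2E,4E)-3-methyl-5-[(1R)-2,6,6-trimethylcyclohex-2-en-1-yl]penta-2,4-dienoate | CC1=CCCC(C)(C)[C@H]1/C=C/C(C)=C/C(=O)OCC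
F4 | step 8 | (2E,4E)-3-methyl-5-[(1R)-2,6,6-trimethylcyclohex-2-en-1-yl]penta-2,4-dien-1-ol | CC1=CCCC(C)(C)[C@H]1/C=C/C(C)=C/CO
F5 | step 8 | (2E,4E)-3-methyl-5-[(1R)-2,6,6-trimethylcyclohex-2-en-1-yl]penta-2,4-dienal | CC1=CCCC(C)(C)[C@H]1/C=C/C(C)=C/C=O
F6 | step 7 | tert-butyl{[(1R)-4-[(3E,5E,7E)-3,7-dimethyldeca-3,5,7-trien-1,9-diyn-1-yl]-3,5,5-trimethylcyclohex-3-en-1-yl]oxy}dimethylsilane | C#C/C=C(C)/C=C/C=C(\C)C#CC1=C(C)C[C@@H](O[Si](C)(C)C(C)(C)C)CC1(C)C
F7 | step 7 | (E)-alkenylzirconocene chloride of F6 (Cp2Zr(Cl) on the terminal carbon) | Cl[Zr](C1C=CC=C1)(C1C=CC=C1)/C=C/C=C(C)/C=C/C=C(\C)C#CC1=C(C)C[C@@H](O[Si](C)(C)C(C)(C)C)CC1(C)C
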